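**Retrosynthetic overview**
1. Target 7 ⇒ terminal alkene 6; the side-chain methyl ketone comes last, by Wacker oxidation (C–O bond).
2. 6 ⇒ 3-methoxy-2-methylquinolin-4(1H)-one 3 + 12-bromo-1-dodecene 4, by lateral C-alkylation of the 2-methyl dianion 5.
3. 3 ⇒ 2-methylquinolin-4(1H)-one 1, by direct C3–H methoxylation (the C3–OMe bond; key step and new chemistry, run first on the cheapest material).
4. Ring formation: none. The quinolin-4(1H)-one bicycle is bought complete in 1 and only decorated.

Assumption: the target SMILES has no stereocentre or stereogenic double bond, so the compound is achiral and no stereocontrol is needed; 12-bromo-1-dodecene is taken as a catalogue reagent.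

**Route**

Step 1
Reactants: 1 2-methylquinolin-4(1H)-one
Product: 3 3-methoxy-2-methylquinolin-4(1H)-one, via 3-[acetoxy(phenyl)-λ3-iodanyl]-2-methylquinolin-4(3H)-one 2 (not isolated)
Conditions: PhI(OAc)2 (1.1 equiv, in portions), MeOH/HFIP (4:1), 0 °C → rt
Reagents that add atoms: methanol, CO
Why: Proposed new method: direct C3–H methoxylation of an N–H 4-quinolone by iodine(III) umpolung — the enaminone carbon C3 (the only nucleophilic carbon, the site that is halogenated by electrophiles) attacks PhI(OAc)2 to give the C3-bound λ3-iodane 2, methanol (solvent, large excess over acetate) displaces the hypernucleofuge PhI at this α-keto/α-imino carbon, and tautomerisation restores the quinolone; the closest known reaction types are PhI(OAc)2 α-acyloxylation of enaminones, iodine(III) α-methoxylation of ketones in methanol and PhI(OAc)2/halide C3-halogenation of 4-quinolones.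

Step 2
Reactants: 3 3-methoxy-2-methylquinolin-4(1H)-one; 4 12-bromo-1-dodecene
Product: 6 3-methoxy-2-(tridec-12-en-1-yl)quinolin-4(1H)-one, via lithium 2-(lithiomethyl)-3-methoxyquinolin-4-olate 5 (not isolated)
Conditions: n-BuLi (2.1 equiv), THF, –78 → 0 °C; then 4 (1.1 equiv), –78 °C → rt; aq. NH4Cl
Reagents that add atoms: none
Why: Lateral metalation/alkylation — the first equivalent of base removes N–H, the second removes a proton of the 2-methyl group (aza-enolate type carbanion, chelated by the 3-OMe oxygen), and this most basic site of dianion 5 undergoes SN2 C-alkylation with the primary bromide.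

Step 3
Reactants: 6 3-methoxy-2-(tridec-12-en-1-yl)quinolin-4(1H)-one
Product: 7 3-methoxy-2-(12-oxotridecyl)quinolin-4(1H)-one
Conditions: PdCl2 (10 mol%), CuCl (30 mol%), O2 (1 atm), DMF/H2O (7:1), rt
Reagents that add atoms: water, O
Why: Tsuji–Wacker oxidation — Markovnikov hydroxypalladation of the unhindered terminal alkene and β-hydride elimination give the methyl ketone, while the quinolone and aryl methyl ether are inert to Pd(II)/Cu/O2.

**Compound list**
1 | 2-methylquinolin-4(1H)-one | Cc1cc(=O)c2ccccc2[nH]1 | starting material
2 | 3-[acetoxy(phenyl)-λ3-iodanyl]-2-methylquinolin-4(3H)-one (transient, racemic at C3) | CC(=O)OI(c1ccccc1)C1C(C)=Nc2ccccc2C1=O | intermediate (not isolated)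
3 | 3-methoxy-2-methylquinolin-4(1H)-one | COc1c(C)[nH]c2ccccc2c1=O | intermediate
4 | 12-bromo-1-dodecene | C=CCCCCCCCCCCBr | starting material
5 | lithium 2-(lithiomethyl)-3-methoxyquinolin-4-olate (dianion of 3) | [Li]Cc1nc2ccccc2c(O[Li])c1OC | intermediate (not isolated)
6 | 3-methoxy-2-(tridec-12-en-1-yl)quinolin-4(1H)-one | COc1c(CCCCCCCCCCCC=C)[nH]c2ccccc2c1=O | intermediate
7 | 3-methoxy-2-(12-oxotridecyl)quinolin-4(1H)-one (achiral) | COc1c(CCCCCCCCCCCC(C)=O)[nH]c2ccccc2c1=O | target

**Totals**
Total step count: 3. Longest linear sequence: 3 steps (1 → 3 → 6 → 7).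

**Three steps most likely to fail, with fallbacks**

Step 1 (proposed new method). Three things can go wrong: the C3-iodane may settle as a stable iodonium betaine or transfer an aryl group instead of being displaced by methanol; acetate may be captured in place of methanol; or the more electron-rich product 3 may be oxidised a second time at C3. Fallback with known chemistry, setting out from 1: electrophilic iodination with N-iodosuccinimide in DMF at rt gives 3-iodo-2-methylquinolin-4(1H)-one F1. Copper-catalysed Ullmann-type methoxylation (CuI 10 mol%, 1,10-phenanthroline 20 mol%, NaOMe 3 equiv, MeOH/DMF, 110 °C, sealed tube) then replaces iodide by methoxide and returns to the route at 3.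

Step 2. The dianion of the N–H quinolone may be poorly soluble or incompletely formed, or the bromide may alkylate N or O. Fallback, setting out from 3: POCl3 at 90 °C masks the quinolone as 4-chloro-3-methoxy-2-methylquinoline F2. LDA in THF at –78 °C deprotonates the 2-methyl group (textbook lateral lithiation of a 2-methylquinoline) to [(4-chloro-3-methoxyquinolin-2-yl)methyl]lithium F3, which is alkylated in the same flask with 4 to give 4-chloro-3-methoxy-2-(tridec-12-en-1-yl)quinoline F4. Hydrolysis of the 4-chloride (AcOH/H2O, NaOAc, 110 °C) regenerates the quinolone and returns to the route at 6.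

Step 3. Pd–H isomerisation of the long-chain alkene can give internal ketone isomers, and the quinolone may bind Pd and slow turnover. Fallback, setting out from 6: Mukaiyama hydration (Co(acac)2 cat., PhSiH3, O2, i-PrOH/THF, rt) gives the Markovnikov alcohol, racemic 2-(12-hydroxytridecyl)-3-methoxyquinolin-4(1H)-one F5. Oxidation with Dess–Martin periodinane in CH2Cl2 destroys that stereocentre and returns to the route at 7.

**Further compounds**
F1 | step 1 | 3-iodo-2-methylquinolin-4(1H)-one | Cc1[nH]c2ccccc2c(=O)c1I
F2 | step 2 | 4-chloro-3-methoxy-2-methylquinoline | COc1c(C)nc2ccccc2c1Cl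
F3 | step 2 | [(4-chloro-3-methoxyquinolin-2-yl)methyl]lithium | [Li]Cc1nc2ccccc2c(Cl)c1OC
F4 | step 2 | 4-chloro-3-methoxy-2-(tridec-12-en-1-yl)quinoline | COc1c(CCCCCCCCCCCC=C)nc2ccccc2c1Cl
F5 | step 3 | rac-2-(12-hydroxytridecyl)-3-methoxyquinolin-4(1H)-one | COc1c(CCCCCCCCCCCC(C)O)[nH]c2ccccc2c1=O
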